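Readings and results are calculated with constants of no real substance.

A small charge of protic impurity, 0.0150 M, stood in these recipes beside 0.315 M of second nucleophile, and I set it aside to ask a plainer thing first: when did a flask stop making other capture product?

| flask | substrate | first nucleophile | second nucleophile | protic impurity | capture agent | temperature | remark | time |
|---|---|---|---|---|---|---|---|---|
| spring | 0.30 M | 0.75 M | 0.315 M | 0.015 M | 0.090 M | 75 °C | run made earlier |  |
| summer | 0.30 M | 0.75 M | 0.44 M | 0.015 M | 0.090 M | 90 °C | run made earlier |  |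
| dusk | 0.30 M | 0.75 M | 0.69 M | 0.015 M | 0.090 M | 75 °C | run made earlier |  |
| dawn | 0.15 M | 0.75 M | 0.315 M | 0.015 M | 0.090 M | 90 °C | run made earlier |  |
| oak | 0.30 M (fed, over 6.0 min) | 0.750 M | 0.315 M | 0.0150 M | 0.0900 M | 90 °C | all else is in the flask from the start; the feed brings no volume worth counting | 15 min |
| ash | 0.30 M | 0.750 M | 0.315 M | 0.0150 M | 0.0900 M |  | everything together at the start at 70 °C, warmed to 90 °C at 6.0 min | 15 min |
| elm | 0.30 M | 0.750 M | 0.315 M (fed, over 6.0 min) | 0.0150 M | 0.0900 M |  | the addition at 70 °C, then warmed to 90 °C; the feed brings no volume worth counting | 15 min |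
| cedar | 0.30 M | 0.750 M | 0.315 M (in portions, 2, over 6.0 min) | 0.0150 M | 0.0900 M | 90 °C | first portion at the start, last at 6.0 min | 15 min |
| alder | 0.30 M | 0.750 M | 0.315 M | 0.0150 M | 0.0900 M | 90 °C | everything together at the start | 15 min |

- the flask that comes out highest in amount of other capture product, in percent of the substrate charged; "all alike" if 1.5 percentage points covers them all (oak / ash / elm / cedar / alder / all alike)
- amount of other capture product at the end, in percent of the substrate charged, oak
- amount of other capture product at the end, in percent of the substrate charged, ash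
- amount of other capture product at the end, in percent of the substrate charged, elm
- amount of other capture product at the end, in percent of the substrate charged, cedar
- amount of other capture product at the end, in percent of the substrate charged, alder



spring run (percent of the substrate charged)

| time / min | other capture product / % | target / % | substrate / % |
|---|---|---|---|
| 1.33 | 9.9 | 4.9 | 84.1 |
| 4.00 | 25.7 | 14.7 | 58.4 |
| 6.00 | 34.4 | 20.4 | 44.9 |
| 10.0 | 44.9 | 27.7 | 26.2 |
| 12.0 | 47.8 | 30.2 | 20.0 |
| 20.0 | 54.5 | 35.0 | 7.0 |

summer run (percent of the substrate charged)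

| time / min | other capture product / % | target / % | substrate / % |
|---|---|---|---|
| 2.00 | 40.5 | 23.9 | 34.3 |
| 4.00 | 54.0 | 31.3 | 11.7 |
| 6.00 | 59.0 | 33.4 | 3.8 |
| 8.00 | 59.9 | 32.7 | 1.6 |
| 10.0 | 60.5 | 31.9 | 0.1 |
| 12.0 | 60.7 | 30.4 | 0.1 |

dusk run (percent of the substrate charged)

| time / min | other capture product / % | target / % | substrate / % |
|---|---|---|---|
| 2.00 | 18.8 | 4.4 | 76.6 |
| 5.00 | 38.4 | 9.1 | 50.9 |
| 8.00 | 52.1 | 13.1 | 33.9 |
| 12.0 | 63.1 | 16.3 | 20.1 |
| 20.0 | 73.7 | 18.4 | 6.9 |
| 25.0 | 75.8 | 18.3 | 3.3 |

The earlier readings carry a scatter of 0.3 percentage points, and the dawn run was the small table I read aloud.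

dawn run (percent of the substrate charged)

| time / min | other capture product / % | target / % | substrate / % |
|---|---|---|---|
| 1.00 | 23.2 | 18.1 | 58.6 |
| 2.00 | 36.1 | 27.9 | 34.3 |
| 3.00 | 43.6 | 33.7 | 19.8 |
| 6.00 | 52.2 | 38.5 | 3.9 |
| 12.0 | 54.1 | 36.0 | 0.3 |

Down its first rows the substrate went from 58.6% to 34.3% to 19.8%, keeping 0.585 and then 0.577 of itself at each equal step. So the fall looked first order, and the summer run, with twice the substrate and more second nucleophile, read the same 34.3% at 2.00 min. From the first row to the fourth the rate constant read 0.542 min⁻¹, so the half-life of the substrate at 90 °C read 1.28 min: the time in which whatever substrate stands is halved.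

The last two rows showed what that count was for. From 6.00 min to 12.0 min the substrate lost 3.6 points while other capture product gained 1.9 points. My rule, taken from this pair of rows, was that once the whole charge is in, other capture product gains no more than the substrate still left, and I counted half-lives from the last substrate in.

Alder, with everything in at the start, had 11.7 half-lives, from which I reckoned 0.0295% of the substrate at the end. Oak's feed ended at 6.0 min, so oak had 7.04 half-lives after it. For the feed's end I estimated oak's substrate as the feed rate over the rate constant, 30.8% of the charge, so I reckoned 0.234% at the end.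

The forecast named ash highest, with oak 50%, ash 56%, elm 41%, cedar 29% and alder 50%, holding that “the substrate feed changes nothing”.

    substrate → open intermediate (k = 0.536 min⁻¹, Ea = 97.0 kJ mol⁻¹)
    first nucleophile + open intermediate → target (k = 23.6 L mol⁻¹ min⁻¹, Ea = 65.0 kJ mol⁻¹)
    second nucleophile + open intermediate → other capture product (k = 77.4 L mol⁻¹ min⁻¹, Ea = 38.0 kJ mol⁻¹)
    second nucleophile + protic impurity → quenched reagent (k = 36.6 L mol⁻¹ min⁻¹, Ea = 49.0 kJ mol⁻¹)
    target ⇌ isomer of the product (K = 0.708, k = 0.0317 min⁻¹, Ea = 120 kJ mol⁻¹, ΔH = −53.0 kJ mol⁻¹)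
    open intermediate + capture agent → trapped intermediate (k = 0.466 L mol⁻¹ min⁻¹, Ea = 69.0 kJ mol⁻¹)
    (constants at 90 °C)

Ash came out highest at 54.0%, then alder 51.0%, oak 50.9%, elm 47.6% and cedar 32.4%. Oak held 0.240% of substrate against my 0.234%, and cedar, counted from the start like alder, held 0.0322% against 0.0295%. Elm stood 6.6 points above the forecast's 41%, more than its 0.49% of substrate left. Ash's limiting reagent, the substrate, stood at 0.49% of its charge, against 44% for second nucleophile, and ash reads 54.2% at 150 min. In cedar at 15.0 min target was still passing to isomer of the product, made at 0.0101 of the rate it was used up, yet cedar's other capture product reads 32.4% at 150 min.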